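**Plan**
- Retrosynthesis: the acid and O5 are tied back as a six-membered aryl lactone. Ring C is cut at O1–C2 (oxa-Michael addition of an o-tigloylphenol). Then O7–CH3, the C8–prenyl bond (Claisen from O7) and C4a–C4 (Friedel–Crafts acylation) are removed, and last the C6–C1' bond.
- Enabling feature: ring A is a phloroglucinol nucleus whose C6 lies between O5 and O7. C1' (C3 of the octanoic acid, bearing pentyl and CH2CO2H) is an isolated acyclic centre β to the carboxyl carbon. It is therefore the β-carbon of oct-2-enal joined to a ring carbon ortho to a phenolic oxygen.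
- Forward: iminium-catalysed Friedel–Crafts addition of 3,5-bis(benzyloxy)phenol to (E)-oct-2-enal forms C6–C1' and the lactol ring. Oxidation gives the lactone that masks O5 and the acid. Ring A is then dressed (C4a acyl, O7 ether, C8 prenyl, O7 methyl), ring C is closed, and the lactone is opened last.
- Stereochemistry: C1' (R) comes from face shielding in the iminium ion of the (S)-diphenylprolinol silyl ether. C2 (S) and C3 (R) come from quinidine-controlled oxa-Michael addition followed by kinetic protonation, which places the two methyl groups cis.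

Key step: step 1

Remark: intermediates 4–14 are numbered as chroman-2-ones (lactone O1, C2, pentyl at C4); their C4a, C5–O, C6, C7–O, C8 and C8a become C6, O7, C8, O1, C4a and C5 of the target.

**Step 1**
Reactants: 1 3,5-bis(benzyloxy)phenol; 2 (E)-oct-2-enal
Product: 4 (4R)-5,7-bis(benzyloxy)-4-pentylchroman-2-ol (both anomers), via hydroxy aldehyde 3 (not isolated)
Conditions: (S)-2-[diphenyl(trimethylsilyloxy)methyl]pyrrolidine (20 mol%), PhCO2H (20 mol%), toluene, 0 °C
Reagents that add atoms: none
Why: The (S)-diarylprolinol silyl ether condenses with 2 to an E,s-trans iminium ion whose Si face at the β-carbon is covered by the diphenyl(silyloxy)methyl group, so the ring carbon ortho to the free hydroxyl of 1 adds to the Re face and sets C4 as R (C1' of the target); rearomatisation and hydrolysis of the enamine release aldehyde 3 and the catalyst. The closest known reaction type is the iminium-catalysed enantioselective Friedel–Crafts alkylation of electron-rich phenols and naphthols with enals that ends in hemiacetal formation. The ring closes by 6-exo-trig addition of the ortho hydroxyl to the aldehyde carbonyl, which also takes the aldehyde out of further enamine or iminium chemistry. The new stereocentre is controlled by the catalyst alone, since neither partner is chiral. The step needs ortho regioselectivity and enantioface selectivity: the two carbons ortho to the hydroxyl are equivalent, the para carbon is flanked by two benzyloxy groups and lacks the hydrogen-bond assistance of the hydroxyl, and the facial bias comes from the bulky catalyst substituent.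

**Step 2**
Reactants: 4 (4R)-5,7-bis(benzyloxy)-4-pentylchroman-2-ol
Product: 5 (4R)-5,7-bis(benzyloxy)-4-pentylchroman-2-one
Conditions: TEMPO (10 mol%), PhI(OAc)2 (1.3 equiv), CH2Cl2, rt
Reagents that add atoms: none
Why: TEMPO/PhI(OAc)2 oxidation of a lactol to the lactone via the oxoammonium salt is standard, and with both remaining phenols benzylated there is no free phenol to be oxidised, while the benzylic C4 centre is not involved.

**Step 3**
Reactants: 5 (4R)-5,7-bis(benzyloxy)-4-pentylchroman-2-one; 6 (2E)-2-methylbut-2-enoyl chloride (tigloyl chloride)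
Product: 7 (4R)-5,7-bis(benzyloxy)-8-[(2E)-2-methylbut-2-enoyl]-4-pentylchroman-2-one
Conditions: SnCl4 (1.1 equiv), CH2Cl2, −40 to −10 °C
Reagents that add atoms: none
Why: Friedel–Crafts acylation of this 1,3-dialkoxyarene should go to C8, which is para to the 5-benzyloxy and ortho to the 7-benzyloxy group, because C6 is shielded between two benzyloxy groups, and the low temperature should keep the benzyl ethers and the E-enone intact.

**Step 4**
Reactants: 7 (4R)-5,7-bis(benzyloxy)-8-[(2E)-2-methylbut-2-enoyl]-4-pentylchroman-2-one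
Product: 8 (4R)-5,7-dihydroxy-8-[(2E)-2-methylbut-2-enoyl]-4-pentylchroman-2-one
Conditions: BCl3 (4 equiv), C6HMe5 (6 equiv), CH2Cl2, −78 °C; MeOH quench
Reagents that add atoms: none
Why: BCl3 with pentamethylbenzene as cation scavenger is an established low-temperature cleavage of aryl benzyl ethers that leaves alkenes, enones and the lactone alone and prevents C-benzylation of the electron-rich ring, whereas hydrogenolysis would saturate the tigloyl double bond.

**Step 5**
Reactants: 8 (4R)-5,7-dihydroxy-8-[(2E)-2-methylbut-2-enoyl]-4-pentylchroman-2-one; 9 3-chloro-3-methylbut-1-yne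
Product: 10 (4R)-7-hydroxy-8-[(2E)-2-methylbut-2-enoyl]-5-[(2-methylbut-3-yn-2-yl)oxy]-4-pentylchroman-2-one
Conditions: DBU (1.05 equiv), CuCl2·2H2O (1 mol%), MeCN, −5 to 0 °C
Reagents that add atoms: none
Why: Copper-catalysed propargylic etherification with a tertiary propargyl chloride and DBU is selective for the more acidic, unchelated 5-hydroxyl (para to the ketone) because the 7-hydroxyl is tied up in a hydrogen bond to the carbonyl, the same selectivity that is used in chromene annulations of 8-acyl-5,7-dihydroxycoumarins, and the small excess of base at 0 °C should not close ring C.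

**Step 6**
Reactants: 10 (4R)-7-hydroxy-8-[(2E)-2-methylbut-2-enoyl]-5-[(2-methylbut-3-yn-2-yl)oxy]-4-pentylchroman-2-one
Product: 11 (4R)-7-hydroxy-8-[(2E)-2-methylbut-2-enoyl]-5-[(2-methylbut-3-en-2-yl)oxy]-4-pentylchroman-2-one
Conditions: H2 (1 atm), Pd/CaCO3 poisoned with Pb(OAc)2, quinoline, EtOAc, rt
Reagents that add atoms: none
Why: Lindlar semihydrogenation stops a terminal alkyne at the alkene and does not reduce the trisubstituted conjugated double bond of the tigloyl group or the lactone.

**Step 7**
Reactants: 11 (4R)-7-hydroxy-8-[(2E)-2-methylbut-2-enoyl]-5-[(2-methylbut-3-en-2-yl)oxy]-4-pentylchroman-2-one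
Product: 13 (4R)-5,7-dihydroxy-8-[(2E)-2-methylbut-2-enoyl]-6-(3-methylbut-2-enyl)-4-pentylchroman-2-one, via cyclohexadienone 12 (not isolated)
Conditions: toluene, 110 °C (sealed tube)
Reagents that add atoms: none
Why: Aromatic Claisen rearrangement ([3,3]-sigmatropic shift) of the 1,1-dimethylallyl ether can only reach C6 because the other ortho carbon C4a is substituted, and enolisation of dienone 12 restores the phenol with the allyl unit inverted to a linear prenyl group.

**Step 8**
Reactants: 13 (4R)-5,7-dihydroxy-8-[(2E)-2-methylbut-2-enoyl]-6-(3-methylbut-2-enyl)-4-pentylchroman-2-one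
Product: 14 (4R)-7-hydroxy-5-methoxy-8-[(2E)-2-methylbut-2-enoyl]-6-(3-methylbut-2-enyl)-4-pentylchroman-2-one
Conditions: Me3SiCHN2 (1.5 equiv), toluene/MeOH 4:1, 0 °C to rt
Reagents that add atoms: trimethylsilyldiazomethane, C[Si](C)(C)C=[N+]=[N-]
Why: Trimethylsilyldiazomethane in methanol methylates acidic unchelated phenols under neutral conditions, so the 5-hydroxyl para to the ketone is methylated while the hydrogen-bonded 7-hydroxyl and the base-sensitive o-hydroxyaryl enone remain untouched.

**Step 9**
Reactants: 14 (4R)-7-hydroxy-5-methoxy-8-[(2E)-2-methylbut-2-enoyl]-6-(3-methylbut-2-enyl)-4-pentylchroman-2-one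
Product: 16 (4R,8S,9R)-5-methoxy-8,9-dimethyl-6-(3-methylbut-2-enyl)-4-pentyl-3,4,8,9-tetrahydro-2H,10H-pyrano[2,3-f]chromene-2,10-dione, via enol 15 (not isolated)
Conditions: quinidine (20 mol%), chlorobenzene, rt
Reagents that add atoms: none
Why: Cinchona-alkaloid-catalysed intramolecular oxa-Michael addition of o-tigloylphenols (6-endo-trig) is the known route to cis-2,3-dimethylchroman-4-ones: the quinuclidine nitrogen activates the only free hydroxyl (the lactone blocks the other ortho oxygen) while the alkaloid hydroxyl binds the carbonyl, the alkaloid fixes the face of the β-carbon that is attacked (quinidine, the pseudoenantiomer of the quinine that gives the antipodal ring in the 7-hydroxy-8-tigloylcoumarin series, is expected to give 8S), and kinetic protonation of enol 15 anti to the new C8 methyl group sets 9R with the two methyl groups cis.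

**Step 10**
Reactants: 16 (4R,8S,9R)-5-methoxy-8,9-dimethyl-6-(3-methylbut-2-enyl)-4-pentyl-3,4,8,9-tetrahydro-2H,10H-pyrano[2,3-f]chromene-2,10-dione
Product: 17 (3R)-3-[(2S,3R)-5-hydroxy-7-methoxy-2,3-dimethyl-8-(3-methylbut-2-enyl)-4-oxochroman-6-yl]octanoic acid
Conditions: LiOH·H2O (2.05 equiv), THF/H2O 3:1, 0 °C; then 1 M HCl to pH 3
Reagents that add atoms: water, O
Why: Saponification of the aryl lactone with just two equivalents of LiOH at 0 °C is fast, the carboxylate and the ketone-conjugated 5-phenoxide that result consume the hydroxide so that the epimerisable C3 centre is not exposed to excess base, and after acidification the 5-hydroxyl is held by a hydrogen bond to the C4 carbonyl, which disfavours relactonisation.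

**Compound list**
1 | 3,5-bis(benzyloxy)phenol | Oc1cc(OCc2ccccc2)cc(OCc2ccccc2)c1 | starting material
2 | (E)-oct-2-enal | CCCCC/C=C/C=O | starting material
3 | (3R)-3-[2,4-bis(benzyloxy)-6-hydroxyphenyl]octanal | CCCCC[C@H](CC=O)c1c(O)cc(OCc2ccccc2)cc1OCc1ccccc1 | intermediate
4 | (4R)-5,7-bis(benzyloxy)-4-pentylchroman-2-ol (both anomers) | CCCCC[C@@H]1CC(O)Oc2cc(OCc3ccccc3)cc(OCc3ccccc3)c21 | intermediate
5 | (4R)-5,7-bis(benzyloxy)-4-pentylchroman-2-one | CCCCC[C@@H]1CC(=O)Oc2cc(OCc3ccccc3)cc(OCc3ccccc3)c21 | intermediate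
6 | (2E)-2-methylbut-2-enoyl chloride | C/C=C(\C)C(=O)Cl | starting material
7 | (4R)-5,7-bis(benzyloxy)-8-[(2E)-2-methylbut-2-enoyl]-4-pentylchroman-2-one | CCCCC[C@@H]1CC(=O)Oc2c(C(=O)/C(C)=C/C)c(OCc3ccccc3)cc(OCc3ccccc3)c21 | intermediate
8 | (4R)-5,7-dihydroxy-8-[(2E)-2-methylbut-2-enoyl]-4-pentylchroman-2-one | CCCCC[C@@H]1CC(=O)Oc2c(C(=O)/C(C)=C/C)c(O)cc(O)c21 | intermediate
9 | 3-chloro-3-methylbut-1-yne | CC(C)(Cl)C#C | starting material
10 | (4R)-7-hydroxy-8-[(2E)-2-methylbut-2-enoyl]-5-[(2-methylbut-3-yn-2-yl)oxy]-4-pentylchroman-2-one | CCCCC[C@@H]1CC(=O)Oc2c(C(=O)/C(C)=C/C)c(O)cc(OC(C)(C)C#C)c21 | intermediate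
11 | (4R)-7-hydroxy-8-[(2E)-2-methylbut-2-enoyl]-5-[(2-methylbut-3-en-2-yl)oxy]-4-pentylchroman-2-one | CCCCC[C@@H]1CC(=O)Oc2c(C(=O)/C(C)=C/C)c(O)cc(OC(C)(C)C=C)c21 | intermediate
12 | (4R)-7-hydroxy-8-[(2E)-2-methylbut-2-enoyl]-6-(3-methylbut-2-enyl)-4-pentyl-3,4-dihydro-2H-chromene-2,5(6H)-dione (C6 epimers) | CCCCC[C@@H]1CC(=O)OC2=C1C(=O)C(CC=C(C)C)C(O)=C2C(=O)/C(C)=C/C | intermediate
13 | (4R)-5,7-dihydroxy-8-[(2E)-2-methylbut-2-enoyl]-6-(3-methylbut-2-enyl)-4-pentylchroman-2-one | CCCCC[C@@H]1CC(=O)Oc2c(C(=O)/C(C)=C/C)c(O)c(CC=C(C)C)c(O)c21 | intermediate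
14 | (4R)-7-hydroxy-5-methoxy-8-[(2E)-2-methylbut-2-enoyl]-6-(3-methylbut-2-enyl)-4-pentylchroman-2-one | CCCCC[C@@H]1CC(=O)Oc2c(C(=O)/C(C)=C/C)c(O)c(CC=C(C)C)c(OC)c21 | intermediate
15 | (4R,8S)-10-hydroxy-5-methoxy-8,9-dimethyl-6-(3-methylbut-2-enyl)-4-pentyl-3,4-dihydro-2H,8H-pyrano[2,3-f]chromen-2-one | CCCCC[C@@H]1CC(=O)Oc2c3C(O)=C(C)[C@H](C)Oc3c(CC=C(C)C)c(OC)c21 | intermediate
16 | (4R,8S,9R)-5-methoxy-8,9-dimethyl-6-(3-methylbut-2-enyl)-4-pentyl-3,4,8,9-tetrahydro-2H,10H-pyrano[2,3-f]chromene-2,10-dione | CCCCC[C@@H]1CC(=O)Oc2c3C(=O)[C@H](C)[C@H](C)Oc3c(CC=C(C)C)c(OC)c21 | intermediate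
17 | (3R)-3-[(2S,3R)-5-hydroxy-7-methoxy-2,3-dimethyl-8-(3-methylbut-2-enyl)-4-oxochroman-6-yl]octanoic acid | CCCCC[C@H](CC(=O)O)c1c(O)c2c(c(CC=C(C)C)c1OC)O[C@@H](C)[C@@H](C)C2=O | target

**Step count**
Total: 10 steps. Longest linear sequence: 10 steps (1 and 2 to 17).

**Steps most likely to fail**

Step 5. What may go wrong: base-induced oxa-Michael closure of the o-hydroxyaryl enone before the chiral catalyst is applied, which would fix C2 and C3 without control, or ether formation at the chelated 7-hydroxyl. The fallback avoids both the amine base and the alkyne by a Tsuji–Trost O-allylation. 2-Methylbut-3-en-2-ol is converted (n-BuLi, Boc2O, THF) to tert-butyl 2-methylbut-3-en-2-yl carbonate F1. Diol 8 is then treated with F1 and Pd(PPh3)4 (zerovalent palladium, 5 mol%) in THF at 0 °C. Decarboxylation gives a π-allyl complex and tert-butoxide, which deprotonates only the more acidic 5-hydroxyl. The phenoxide attacks the tertiary allyl terminus and gives the 1,1-dimethylallyl ether 11 directly. This fallback sets out from 8 and rejoins the route at 11, replacing steps 5 and 6.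

Step 9. What may go wrong: slow or weakly face-selective ring closure at a phenol crowded by the neighbouring prenyl group, with loss of the cis relationship on long exposure to the amine. The fallback closes ring C before ring A is fully substituted. Allyl ether 11 has an unhindered reacting hydroxyl and no second acidic phenol to bind the alkaloid. It is cyclised with quinidine in chlorobenzene to (4R,8S,9R)-8,9-dimethyl-5-[(2-methylbut-3-en-2-yl)oxy]-4-pentyl-3,4,8,9-tetrahydro-2H,10H-pyrano[2,3-f]chromene-2,10-dione F2. Claisen rearrangement in toluene at 110 °C then gives (4R,8S,9R)-5-hydroxy-8,9-dimethyl-6-(3-methylbut-2-enyl)-4-pentyl-3,4,8,9-tetrahydro-2H,10H-pyrano[2,3-f]chromene-2,10-dione F3. Methylation with Me3SiCHN2 in toluene/MeOH gives 16. All steps after the cyclisation are neutral. This fallback sets out from 11 and rejoins the route at 16.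

Step 10. What may go wrong: epimerisation at C3 (cis to trans) or retro-oxa-Michael opening of ring C by hydroxide, and relactonisation during acidification. The fallback frees the acid without hydroxide. Lactone 16 is transesterified with allyl alcohol under neutral organotin catalysis ((ClBu2Sn)2O, toluene, 60 °C) to prop-2-enyl (3R)-3-[(2S,3R)-5-hydroxy-7-methoxy-2,3-dimethyl-8-(3-methylbut-2-enyl)-4-oxochroman-6-yl]octanoate F4, in which the released 5-hydroxyl is held by the C4 carbonyl. The allyl group is then removed with Pd(PPh3)4 and morpholine in THF at rt to give 17. This fallback sets out from 16 and rejoins the route at 17.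

**Further compounds**
F1 | step 5 | tert-butyl 2-methylbut-3-en-2-yl carbonate | CC(C)(C)OC(=O)OC(C)(C)C=C
F2 | step 9 | (4R,8S,9R)-8,9-dimethyl-5-[(2-methylbut-3-en-2-yl)oxy]-4-pentyl-3,4,8,9-tetrahydro-2H,10H-pyrano[2,3-f]chromene-2,10-dione | CCCCC[C@@H]1CC(=O)Oc2c3C(=O)[C@H](C)[C@H](C)Oc3cc(OC(C)(C)C=C)c21
F3 | step 9 | (4R,8S,9R)-5-hydroxy-8,9-dimethyl-6-(3-methylbut-2-enyl)-4-pentyl-3,4,8,9-tetrahydro-2H,10H-pyrano[2,3-f]chromene-2,10-dione | CCCCC[C@@H]1CC(=O)Oc2c3C(=O)[C@H](C)[C@H](C)Oc3c(CC=C(C)C)c(O)c21
F4 | step 10 | prop-2-enyl (3R)-3-[(2S,3R)-5-hydroxy-7-methoxy-2,3-dimethyl-8-(3-methylbut-2-enyl)-4-oxochroman-6-yl]octanoate | CCCCC[C@H](CC(=O)OCC=C)c1c(O)c2c(c(CC=C(C)C)c1OC)O[C@@H](C)[C@@H](C)C2=O
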